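All constants stand for no real mixture, and the outcome is calculated.

Late in the run you want to know one thing about this flask: is free catalyst still at work, and has it worked long enough to bring the exchanges level?

substrate 0.10 M; free catalyst 4.1 mM; time 2.0 d

    substrate ⇌ dormant form (K1 = 0.755, k1 = 6.21 × 10⁻⁵ /s)
    isomer of the product + free catalyst ⇌ substrate + free catalyst, rate k2*[free catalyst]*[isomer of the product] forward; the back reaction follows from the equilibrium constant (k2 = 0.0436 /M/s)
    free catalyst → spent catalyst (k3 = 1.16 × 10⁻⁷ /s)
    substrate + free catalyst ⇌ target + free catalyst, rate k4*[substrate]*[free catalyst] forward; the back reaction follows from the equilibrium constant (K4 = 1.0, k4 = 1.82 /M/s)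
    target + free catalyst ⇌ isomer of the product + free catalyst, rate k5*[free catalyst]*[target] forward; the back reaction follows from the equilibrium constant (K5 = 0.34, k5 = 0.0451 /M/s)

- at 2.0 d, what has stopped the reaction, if anything has (no working catalyst is left / it is still moving / forward and back rates have come level / all of the substrate has reacted)
- how much of the substrate has reacted by 2.0 d
- how much target there is at 2.0 d, in percent of the substrate charged
- how much isomer of the product there is at 2.0 d, in percent of the substrate charged

- what has gone from substrate into another species counts as reacted, even if it can come back
- the reaction counts as stopped when no species that holds the substrate changes by six tenths of a point or more over the second half of the time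
- run time (flask): 2.0 d

Begin with the balance of the reagent charged in the smaller amount, the catalyst, at 4.1 mM against 0.10 M of substrate. The exchanges give it back unchanged, and it leaves by the death step, so c(free catalyst) + c(spent catalyst) stays at 4.1 mM. Over the run:

exponent of the death step = 0.0200

mean c(free catalyst) as a share of the charge = (1 − exp(−0.0200)) / 0.0200 = 99.0%

Now take two extreme flasks. If the catalyst is dead from the start, substrate and dormant form alone exchange:

reacted = 0.755 / (1 + 0.755) = 43.0%

If the catalyst never dies and the exchanges come level, substrate, target, isomer of the product and dormant form stand as 1 : 1.0 : 0.340 : 0.755:

substrate left = 32.3%, reacted = 67.7%, target = 32.3%, isomer of the product = 11.0%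

The real flask lies between these, and you can place it with one number:

0.0436 /M/s × 4.1 mM × 2.0 d × 99.0% / ln 2 = 44.1

I call this the half-life count: the mean free catalyst times the time, expressed in forward half-lives of the catalysed step with the smallest forward constant, 0.0436 /M/s, with the way back of that step not counted. It is far above one, and the dormant exchange, with a relaxation half-life of 0.0556 d, is short against 2.0 d. So I place this flask at the living extreme and commit to its figures.

The forecast says forward and back rates have come level, with 67.7% reacted, 32.3% target and 11% isomer of the product, on the grounds that “the system should reach full equilibrium”.

The simulation gives forward and back rates have come level, with 67.7% reacted, 32.3% target and 11.0% isomer of the product.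

With its count of 44.1, this flask shows substrate at 32.3% after 1.00 d and 32.3% after 2.00 d. Now take the neighbour flask, charged with 0.0016 M of free catalyst and otherwise the same. Its mean free share comes from the same exponent, so its count falls with the charge to 17.2, lower than this flask's but still far above one. The neighbour flask ends with 98.0% of its catalyst free, 67.7% of the substrate reacted, 32.3% target and 11.0% isomer of the product.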